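**Strategy**

The eleven-membered ring (target numbering: C1 carries the vanillate, C2=C3 is the E-alkene, C4 the free carbinol, C6=C7 the Z-alkene, C11 the CMe2 carbon) is closed last by a four-carbon ring enlargement. Its 1,5-diene C2=C3–C4–C5–C6=C7 with a latent C7 carbonyl is the retron of an anionic oxy-Cope rearrangement of a cis-1-vinyl-2-alkenylcycloheptan-1-ol (ring C7–C8–C9–C10–C11–C1–C2). One operation breaks C2–C7, forms C4–C5, sets the E-alkene and, by chirality transfer from C2 through an E-enol ether, the C4 stereocentre; the geometry-defined C7 enolate is trapped as the triflate that becomes the Z-alkene methyl.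

Key step: step 10

Remark on labels: in the Why lines C1–C11 are the ring atoms of the target, carried through all intermediates. In the cycloheptane intermediates the IUPAC locants 1, 2, 3, 4 correspond to target C7, C2, C1, C11.
Assumption: the quinine-derived 9-amino(9-deoxy)epi-cinchona amine salt gives the (2S,3S)-epoxide 7; if it gives the antipode, the quinidine-derived pseudoenantiomer is used.

**Route**

Step 1
Reactants: 1 3-methylcyclohex-2-en-1-one
Product: 3 3,3-dimethyl-1-(trimethylsilyloxy)cyclohex-1-ene, via lithium enolate 2 (not isolated)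
Conditions: Me2CuLi, Et2O, 0 °C; then TMSCl, Et3N, −78 °C → rt
Reagents that add atoms: lithium dimethylcuprate, [Li+].C[Cu-]C; chlorotrimethylsilane, C[Si](C)(C)Cl
Why: Conjugate addition of the Gilman cuprate builds the quaternary CMe2 carbon (C11), and O-silylation of the regiodefined enolate fixes the enol double bond on the side of that carbon (1,4-addition with enolate trapping).

Step 2
Reactants: 3 3,3-dimethyl-1-(trimethylsilyloxy)cyclohex-1-ene
Product: 4 5,5-dimethyl-1-(trimethylsilyloxy)bicyclo[4.1.0]heptane (racemic)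
Conditions: Et2Zn, CH2I2, CH2Cl2, 0 °C → rt
Reagents that add atoms: diiodomethane, ICI
Why: Simmons–Smith cyclopropanation (zinc carbenoid from Et2Zn/CH2I2) is fast on the electron-rich silyl enol ether and delivers the one carbon needed for ring enlargement; both new centres are lost again in step 3.

Step 3
Reactants: 4 5,5-dimethyl-1-(trimethylsilyloxy)bicyclo[4.1.0]heptane
Product: 6 4,4-dimethylcyclohept-2-en-1-one, via β-chloro ketone 5 (not isolated)
Conditions: FeCl3, DMF, 0 °C → rt; then NaOAc, MeOH, reflux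
Reagents that add atoms: none
Why: Saegusa-type oxidative ring expansion: one-electron oxidation of the siloxycyclopropane by FeCl3 cleaves the internal cyclopropane bond to the ring-enlarged β-keto radical, which takes up chlorine, and base then eliminates HCl to the conjugated cycloheptenone.

Step 4
Reactants: 6 4,4-dimethylcyclohept-2-en-1-one
Product: 7 (2S,3S)-2,3-epoxy-4,4-dimethylcycloheptan-1-one
Conditions: 9-amino(9-deoxy)epiquinine·2 TFA (10 mol %), 50% aq. H2O2, dioxane, 35 °C
Reagents that add atoms: hydrogen peroxide, OO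
Why: Iminium-catalysed Weitz–Scheffer (nucleophilic) epoxidation, in which the cinchona primary amine salt exposes one enone face to the peroxide, should set C1 and C2 as the cis (2S,3S) oxirane; the C1 configuration is kept to the target.

Step 5
Reactants: 7 (2S,3S)-2,3-epoxy-4,4-dimethylcycloheptan-1-one
Product: 9 (1R,2R,3R)-1,2-diethynyl-4,4-dimethylcycloheptane-1,3-diol, via bromomagnesium alkoxide 8 (not isolated)
Conditions: HC≡CMgBr, THF, −78 → −20 °C; then LiC≡CH·ethylenediamine, DMSO, 45 °C
Reagents that add atoms: ethynylmagnesium bromide, C#C[Mg]Br; lithium acetylide (ethylenediamine complex), [Li+].[C-]#C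
Why: 1,2-Addition of the alkynyl Grignard reagent anti to the oxirane sets C7 (alkoxide cis to the oxirane), and SN2 opening of the oxirane by acetylide at C2 with inversion (C1 is screened by the CMe2 group, whereas C2 is flanked only by the slim ethynyl carbinol) places the C2 carbon substituent trans to the C7 oxygen and leaves C1 untouched.

Step 6
Reactants: 9 (1R,2R,3R)-1,2-diethynyl-4,4-dimethylcycloheptane-1,3-diol
Product: 10 (1S,2R,3R)-2-ethynyl-4,4-dimethyl-1-vinylcycloheptane-1,3-diol
Conditions: Red-Al, THF, 0 °C → rt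
Reagents that add atoms: none
Why: Alkoxide-directed trans-hydroalumination by the alkoxyaluminium hydride is specific for the propargylic alkyne on C7, so that it alone should be taken to the vinyl group while the homopropargylic alkyne on C2 survives at this temperature.

Step 7
Reactants: 10 (1S,2R,3R)-2-ethynyl-4,4-dimethyl-1-vinylcycloheptane-1,3-diol
Product: 11 (1S,2R,3R)-3-(tert-butyldimethylsilyloxy)-2-ethynyl-4,4-dimethyl-1-vinylcycloheptan-1-ol
Conditions: TBSOTf (1.1 equiv), 2,6-lutidine, CH2Cl2, −78 °C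
Reagents that add atoms: tert-butyldimethylsilyl trifluoromethanesulfonate, CC(C)(C)[Si](C)(C)OS(=O)(=O)C(F)(F)F
Why: Silylation with the silyl triflate at low temperature discriminates the secondary C1 hydroxyl from the tertiary C7 hydroxyl, which must stay free as the future alkoxide.

Step 8
Reactants: 11 (1S,2R,3R)-3-(tert-butyldimethylsilyloxy)-2-ethynyl-4,4-dimethyl-1-vinylcycloheptan-1-ol
Product: 13 (1S,2R,3R)-3-(tert-butyldimethylsilyloxy)-2-[(E)-1-iodoprop-1-en-2-yl]-4,4-dimethyl-1-vinylcycloheptan-1-ol, via alkenylalane 12 (not isolated)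
Conditions: AlMe3, Cp2ZrCl2 (25 mol %), CH2Cl2, 0 °C → rt; then I2, THF, −30 °C
Reagents that add atoms: trimethylaluminium, C[Al](C)C; iodine, II
Why: Zirconium-catalysed carboalumination (Negishi) adds methyl and aluminium syn across the terminal alkyne with aluminium on the terminal carbon, and iodinolysis with retention gives the E-iodoalkene in which iodine is trans to C2.

Step 9
Reactants: 13 (1S,2R,3R)-3-(tert-butyldimethylsilyloxy)-2-[(E)-1-iodoprop-1-en-2-yl]-4,4-dimethyl-1-vinylcycloheptan-1-ol
Product: 14 (1S,2R,3R)-3-(tert-butyldimethylsilyloxy)-2-[(E)-1-(4-methoxybenzyloxy)prop-1-en-2-yl]-4,4-dimethyl-1-vinylcycloheptan-1-ol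
Conditions: CuI (10 mol %), 3,4,7,8-tetramethyl-1,10-phenanthroline (20 mol %), Cs2CO3, 4-methoxybenzyl alcohol, toluene, 80 °C
Reagents that add atoms: 4-methoxybenzyl alcohol, COc1ccc(CO)cc1
Why: Copper-catalysed Ullmann-type C–O coupling of the alkenyl iodide with the primary alcohol retains the alkene geometry and should give the E-enol ether, the trans-placed tertiary hydroxyl being unable to cyclise onto the iodide.

Step 10
Reactants: 14 (1S,2R,3R)-3-(tert-butyldimethylsilyloxy)-2-[(E)-1-(4-methoxybenzyloxy)prop-1-en-2-yl]-4,4-dimethyl-1-vinylcycloheptan-1-ol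
Product: 17 (1E,4S,5E,7R)-7-(tert-butyldimethylsilyloxy)-4-(4-methoxybenzyloxy)-5,8,8-trimethylcycloundeca-1,5-dien-1-yl trifluoromethanesulfonate, via potassium alkoxide 15 (not isolated), via potassium enolate 16 (not isolated)
Conditions: KHMDS, 18-crown-6, THF, 0 °C → rt; then PhNTf2, −78 → 0 °C
Reagents that add atoms: N-phenylbis(trifluoromethanesulfonimide), O=S(=O)(N(c1ccccc1)S(=O)(=O)C(F)(F)F)C(F)(F)F
Why: Deprotonation gives the potassium alkoxide 15, whose anionic oxy-Cope ([3,3]-sigmatropic) shift through a chair transition state cleaves the C2–C7 bond of the cycloheptane and joins C4 to C5, and the potassium enolate 16 so formed is O-sulfonylated by PhNTf2. The closest known reaction type is the alkoxide-accelerated oxy-Cope ring enlargement of 1,2-dialkenylcycloalkan-1-ols with trapping of the regiodefined enolate. The eleven-membered ring is closed as a four-carbon ring enlargement, the new bond forming inside the six-centre chair array and not by an exo or endo cyclisation. The new stereocentre C4 is controlled by C2 of 14 through suprafacial chirality transfer with the OPMB group of the E-enol ether equatorial, which from (2R) should give (4S). The step needs the chair in which the C7–C8 ring bond is axial (O– equatorial) and the C2–C1 bond equatorial, since only it gives the 2E alkene together with the enolate that has C8 cis to C5 (the later 6Z alkene). That chair is secured by the cis relation of the two alkenyl groups set in step 5 (only an axial/equatorial chair is open to them), by the equatorial preference of the ion-paired oxygen and by the 1,3-diaxial strain C1 would meet in the alternative chair, and the enolate regiochemistry (towards C6, not C8) follows from the mechanism.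

Step 11
Reactants: 17 (1E,4S,5E,7R)-7-(tert-butyldimethylsilyloxy)-4-(4-methoxybenzyloxy)-5,8,8-trimethylcycloundeca-1,5-dien-1-yl trifluoromethanesulfonate
Product: 18 tert-butyl{[(1R,2E,4S,6Z)-4-(4-methoxybenzyloxy)-3,7,11,11-tetramethylcycloundeca-2,6-dien-1-yl]oxy}dimethylsilane
Conditions: Fe(acac)3 (5 mol %), MeMgBr, THF/NMP, −30 → 0 °C
Reagents that add atoms: methylmagnesium bromide, C[Mg]Br
Why: Iron-catalysed Kumada-type cross-coupling of the alkenyl triflate with the methyl Grignard reagent proceeds with retention, so the methyl group takes the place of the triflate and C8 stays cis to C5, which is the 6Z alkene.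

Step 12
Reactants: 18 tert-butyl{[(1R,2E,4S,6Z)-4-(4-methoxybenzyloxy)-3,7,11,11-tetramethylcycloundeca-2,6-dien-1-yl]oxy}dimethylsilane
Product: 19 (1R,2E,4S,6Z)-4-(4-methoxybenzyloxy)-3,7,11,11-tetramethylcycloundeca-2,6-dien-1-ol
Conditions: TBAF, THF, 0 °C → rt
Reagents that add atoms: none
Why: Fluoride-mediated desilylation frees the C1 hydroxyl, while the PMB ether and both alkenes are inert.

Step 13
Reactants: 19 (1R,2E,4S,6Z)-4-(4-methoxybenzyloxy)-3,7,11,11-tetramethylcycloundeca-2,6-dien-1-ol; 20 4-acetoxy-3-methoxybenzoic acid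
Product: 22 (1R,2E,4S,6Z)-4-(4-methoxybenzyloxy)-3,7,11,11-tetramethylcycloundeca-2,6-dien-1-yl 4-acetoxy-3-methoxybenzoate, via acid chloride 21 (not isolated)
Conditions: 20, (COCl)2, cat. DMF, CH2Cl2, 0 °C → rt; then 19, Et3N, DMAP, CH2Cl2, 0 °C → rt
Reagents that add atoms: none
Why: DMAP-catalysed acylation of the hindered neopentyl-type allylic alcohol by the acid chloride takes place at oxygen with retention at C1, the aryl acetate being far less electrophilic than the acid chloride.

Step 14
Reactants: 22 (1R,2E,4S,6Z)-4-(4-methoxybenzyloxy)-3,7,11,11-tetramethylcycloundeca-2,6-dien-1-yl 4-acetoxy-3-methoxybenzoate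
Product: 23 (1R,2E,4S,6Z)-4-hydroxy-3,7,11,11-tetramethylcycloundeca-2,6-dien-1-yl 4-acetoxy-3-methoxybenzoate
Conditions: DDQ, CH2Cl2/pH 7 buffer, 0 °C
Reagents that add atoms: none
Why: Oxidative cleavage of the p-methoxybenzyl ether by DDQ (benzylic hydride abstraction, then hydrolysis of the oxocarbenium ion) under buffered conditions frees the C4 hydroxyl without ionising the allylic ester.

Step 15
Reactants: 23 (1R,2E,4S,6Z)-4-hydroxy-3,7,11,11-tetramethylcycloundeca-2,6-dien-1-yl 4-acetoxy-3-methoxybenzoate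
Product: 24 (1R,2E,4S,6Z)-4-hydroxy-3,7,11,11-tetramethylcycloundeca-2,6-dien-1-yl 4-hydroxy-3-methoxybenzoate (CNP0234435.1)
Conditions: K2CO3 (cat.), MeOH, 0 °C
Reagents that add atoms: none
Why: Mild methanolysis (transesterification) cleaves the activated phenyl acetate much faster than the hindered secondary benzoate, which releases the phenol and should give the target.

**Compound list**

1 | 3-methylcyclohex-2-en-1-one | CC1=CC(=O)CCC1 | starting material
2 | lithium 3,3-dimethylcyclohex-1-en-1-olate | [Li+].[O-]C1=CC(C)(C)CCC1 | intermediate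
3 | 3,3-dimethyl-1-(trimethylsilyloxy)cyclohex-1-ene | C[Si](C)(C)OC1=CC(C)(C)CCC1 | intermediate
4 | 5,5-dimethyl-1-(trimethylsilyloxy)bicyclo[4.1.0]heptane (racemic) | C[Si](C)(C)OC12CCCC(C)(C)C1C2 | intermediate
5 | 3-chloro-4,4-dimethylcycloheptan-1-one (racemic) | O=C1CC(Cl)C(C)(C)CCC1 | intermediate
6 | 4,4-dimethylcyclohept-2-en-1-one | O=C1C=CC(C)(C)CCC1 | intermediate
7 | (2S,3S)-2,3-epoxy-4,4-dimethylcycloheptan-1-one | O=C1CCCC(C)(C)[C@@H]2O[C@H]12 | intermediate
8 | bromomagnesium (1S,2S,3S)-1-ethynyl-2,3-epoxy-4,4-dimethylcycloheptan-1-olate | C#C[C@@]1(O[Mg]Br)CCCC(C)(C)[C@@H]2O[C@H]12 | intermediate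
9 | (1R,2R,3R)-1,2-diethynyl-4,4-dimethylcycloheptane-1,3-diol | C#C[C@@]1(O)CCCC(C)(C)[C@H](O)[C@H]1C#C | intermediate
10 | (1S,2R,3R)-2-ethynyl-4,4-dimethyl-1-vinylcycloheptane-1,3-diol | C=C[C@@]1(O)CCCC(C)(C)[C@H](O)[C@H]1C#C | intermediate
11 | (1S,2R,3R)-3-(tert-butyldimethylsilyloxy)-2-ethynyl-4,4-dimethyl-1-vinylcycloheptan-1-ol | C=C[C@@]1(O)CCCC(C)(C)[C@H](O[Si](C)(C)C(C)(C)C)[C@H]1C#C | intermediate
12 | O-dimethylaluminium alkoxide of the (E)-alkenyl(dimethyl)alane from 11 | C=C[C@@]1(O[Al](C)C)CCCC(C)(C)[C@H](O[Si](C)(C)C(C)(C)C)[C@H]1/C(C)=C/[Al](C)C | intermediate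
13 | (1S,2R,3R)-3-(tert-butyldimethylsilyloxy)-2-[(E)-1-iodoprop-1-en-2-yl]-4,4-dimethyl-1-vinylcycloheptan-1-ol | C=C[C@@]1(O)CCCC(C)(C)[C@H](O[Si](C)(C)C(C)(C)C)[C@H]1/C(C)=C/I | intermediate
14 | (1S,2R,3R)-3-(tert-butyldimethylsilyloxy)-2-[(E)-1-(4-methoxybenzyloxy)prop-1-en-2-yl]-4,4-dimethyl-1-vinylcycloheptan-1-ol | C=C[C@@]1(O)CCCC(C)(C)[C@H](O[Si](C)(C)C(C)(C)C)[C@H]1/C(C)=C/OCc1ccc(OC)cc1 | intermediate
15 | potassium alkoxide of 14 | [K+].C=C[C@@]1([O-])CCCC(C)(C)[C@H](O[Si](C)(C)C(C)(C)C)[C@H]1/C(C)=C/OCc1ccc(OC)cc1 | intermediate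
16 | potassium (1E,4S,5E,7R)-7-(tert-butyldimethylsilyloxy)-4-(4-methoxybenzyloxy)-5,8,8-trimethylcycloundeca-1,5-dien-1-olate | [K+].CC(C)(C)[Si](C)(C)O[C@@H]1/C=C(\C)[C@@H](OCc2ccc(OC)cc2)C/C=C(/[O-])CCCC1(C)C | intermediate
17 | (1E,4S,5E,7R)-7-(tert-butyldimethylsilyloxy)-4-(4-methoxybenzyloxy)-5,8,8-trimethylcycloundeca-1,5-dien-1-yl trifluoromethanesulfonate | CC(C)(C)[Si](C)(C)O[C@@H]1/C=C(\C)[C@@H](OCc2ccc(OC)cc2)C/C=C(/OS(=O)(=O)C(F)(F)F)CCCC1(C)C | intermediate
18 | tert-butyl{[(1R,2E,4S,6Z)-4-(4-methoxybenzyloxy)-3,7,11,11-tetramethylcycloundeca-2,6-dien-1-yl]oxy}dimethylsilane | CC(C)(C)[Si](C)(C)O[C@@H]1/C=C(\C)[C@@H](OCc2ccc(OC)cc2)C/C=C(/C)CCCC1(C)C | intermediate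
19 | (1R,2E,4S,6Z)-4-(4-methoxybenzyloxy)-3,7,11,11-tetramethylcycloundeca-2,6-dien-1-ol | O[C@@H]1/C=C(\C)[C@@H](OCc2ccc(OC)cc2)C/C=C(/C)CCCC1(C)C | intermediate
20 | 4-acetoxy-3-methoxybenzoic acid | COc1cc(C(=O)O)ccc1OC(C)=O | starting material
21 | 4-acetoxy-3-methoxybenzoyl chloride | COc1cc(C(=O)Cl)ccc1OC(C)=O | intermediate
22 | (1R,2E,4S,6Z)-4-(4-methoxybenzyloxy)-3,7,11,11-tetramethylcycloundeca-2,6-dien-1-yl 4-acetoxy-3-methoxybenzoate | COc1cc(C(=O)O[C@@H]2/C=C(\C)[C@@H](OCc3ccc(OC)cc3)C/C=C(/C)CCCC2(C)C)ccc1OC(C)=O | intermediate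
23 | (1R,2E,4S,6Z)-4-hydroxy-3,7,11,11-tetramethylcycloundeca-2,6-dien-1-yl 4-acetoxy-3-methoxybenzoate | COc1cc(C(=O)O[C@@H]2/C=C(\C)[C@@H](O)C/C=C(/C)CCCC2(C)C)ccc1OC(C)=O | intermediate
24 | (1R,2E,4S,6Z)-4-hydroxy-3,7,11,11-tetramethylcycloundeca-2,6-dien-1-yl 4-hydroxy-3-methoxybenzoate (CNP0234435.1) | COc1cc(C(=O)O[C@@H]2/C=C(\C)[C@@H](O)C/C=C(/C)CCCC2(C)C)ccc1O | target

**Count and risks**

Total step count: 15. Longest linear sequence: 15 steps (1 → 24); acid 20 enters in step 13.

Steps most likely to fail: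

1. Step 10 (key step). The rearrangement may partition between the two axial/equatorial chairs, which would give the other enolate geometry or the C4 epimer. The silyl group on O–C1 may migrate to the C7 alkoxide. The free potassium enolate may suffer proton transfer or sulfonylation at carbon before O-triflation. The fallback answers the enolate-handling risks; it sets out from 14 and comes back at 17. The alkoxide is generated with KH/18-crown-6 in THF, and as soon as the rearrangement is complete the enolate is silylated at −78 °C with Me3SiCl/Et3N. This should give the isolable trimethylsilyl enol ether tert-butyl{[(1R,2E,4S,6E)-4-(4-methoxybenzyloxy)-3,11,11-trimethyl-7-(trimethylsilyloxy)cycloundeca-2,6-dien-1-yl]oxy}dimethylsilane F1, in which regio- and stereochemistry are locked. MeLi in THF at 0 °C then regenerates the lithium enolate of the same geometry, and N-(5-chloro-2-pyridyl)triflimide converts it into 17.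

2. Step 5. The acetylide may open the oxirane at C1 instead of C2 (both positions neighbour fully substituted carbons), and the basic medium may enolise or isomerise the epoxy ketone.

3. Step 9. Oxidative addition at the hindered trisubstituted iodoalkene may be slow, so that protodeiodination, loss of the E geometry or hydrolysis of the enol ether compete. The fallback bypasses 13; it sets out from 11 and comes back at 14. Copper-catalysed syn-methylboration of the terminal alkyne (CuCl/Xantphos, B2pin2, MeI, NaOt-Bu) should give (1S,2R,3R)-3-(tert-butyldimethylsilyloxy)-4,4-dimethyl-2-[(E)-1-(4,4,5,5-tetramethyl-1,3,2-dioxaborolan-2-yl)prop-1-en-2-yl]-1-vinylcycloheptan-1-ol F2. Oxidative Chan–Lam-type etherification with 4-methoxybenzyl alcohol (Cu(OAc)2, Et3N, 4 Å sieves, air, rt) then gives 14 with retention of the alkene geometry.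

Further compounds
F1 | step 10 | tert-butyl{[(1R,2E,4S,6E)-4-(4-methoxybenzyloxy)-3,11,11-trimethyl-7-(trimethylsilyloxy)cycloundeca-2,6-dien-1-yl]oxy}dimethylsilane | CC(C)(C)[Si](C)(C)O[C@@H]1/C=C(\C)[C@@H](OCc2ccc(OC)cc2)C/C=C(/O[Si](C)(C)C)CCCC1(C)C
F2 | step 9 | (1S,2R,3R)-3-(tert-butyldimethylsilyloxy)-4,4-dimethyl-2-[(E)-1-(4,4,5,5-tetramethyl-1,3,2-dioxaborolan-2-yl)prop-1-en-2-yl]-1-vinylcycloheptan-1-ol | C=C[C@@]1(O)CCCC(C)(C)[C@H](O[Si](C)(C)C(C)(C)C)[C@H]1/C(C)=C/B1OC(C)(C)C(C)(C)O1
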